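**Retrosynthetic overview**

1. The target is freed by desilylation of 22. The C8–C9 bond of 22 comes from a Liebeskind–Srogl union of ring thioester 15 with the (Z)-alkenylstannane 21, which brings the Z-alkene, its methyl group and the decanoate in one piece.
2. Thioester 15 goes back through enone ester 12 (Saegusa–Ito desaturation to C4=C5, oxidation at C3) to hydroxy ester 9.
3. The strategy rests on this feature: C7, C1, C6 with its methyl and oxygen, C5, C4, C3 and C2 with both methyls are the intact carbon chain of linalool. The six-membered carbocycle, the only ring and formed once, lacks only the bond between quaternary C2 and C1, which is closed by a Cp2TiCl epoxide-opening 6-exo radical cyclisation of epoxy enoate 7.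
4. 7 comes from (S)-linalool by silylation, Shi epoxidation, ozonolysis and Wittig olefination; 21 comes from but-2-yn-1-ol (trans-hydroalumination/iodination, stannylation) and decanoyl chloride.

Key step: step 5

**Remarks**

- Numbering: ring C1 (CH bearing the chain), C2 (CMe2), C3 (C=O), C4=C5, C6 (C(Me)OH); chain C7 (CH2), C8 (C=O), C9(Me)=C10, C11 (CH2O).
- The target is (1R,6S) with the C1 arm cis to the C6 oxygen, and the C9=C10 alkene is Z (C8 carbonyl cis to C11).
- Assumption: the target rests as the open γ-hydroxy ketone drawn, not as its cyclic hemiketal.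
- Assumption: (S)-(+)-linalool is bought in high enantiomeric purity, since C6 and hence the absolute configuration come from it.
- Assumption: the D-fructose-derived Shi ketone gives the (2R)-oxirane, as its spiro transition-state model predicts; C3 is oxidised later, so an error here would not reach the target.
- The enoate is built by ozonolysis/Wittig olefination, because a vinyl group on a silylated, fully substituted carbinol is a sluggish metathesis partner.

**Route**

Step 1
Reactants: 1 (S)-linalool
Product: 2 triethyl{[(3S)-3,7-dimethylocta-1,6-dien-3-yl]oxy}silane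
Conditions: TESOTf, 2,6-lutidine, CH2Cl2, −78 to 0 °C
Reagents that add atoms: triethylsilyl trifluoromethanesulfonate, CC[Si](CC)(CC)OS(=O)(=O)C(F)(F)F
Why: O-silylation with a silyl triflate and a hindered pyridine base works even on a tertiary allylic alcohol, and the ether later prevents cyclo-etherification onto the epoxide and lactonisation onto the ester; the stereocentre is not touched.

Step 2
Reactants: 2 triethyl{[(3S)-3,7-dimethylocta-1,6-dien-3-yl]oxy}silane
Product: 3 triethyl{[(3S)-5-[(2R)-3,3-dimethyloxiran-2-yl]-3-methylpent-1-en-3-yl]oxy}silane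
Conditions: 1,2:4,5-di-O-isopropylidene-β-D-erythro-hexo-2,3-diulo-2,6-pyranose (D-fructose-derived Shi ketone, 30 mol%), KHSO5 (as Oxone), K2CO3, Bu4NHSO4, MeCN/CH2(OMe)2/aq. Na2B4O7 buffer (pH 10.5), 0 °C
Reagents that add atoms: potassium peroxymonosulfate, [K+].[O-]S(=O)(=O)OO
Why: Shi epoxidation, in which the electrophilic chiral dioxirane should react with the trisubstituted alkene far faster than with the vinyl group and deliver oxygen through a spiro transition state to the face that gives the (2R)-oxirane.

Step 3
Reactants: 3 triethyl{[(3S)-5-[(2R)-3,3-dimethyloxiran-2-yl]-3-methylpent-1-en-3-yl]oxy}silane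
Product: 5 (2S)-4-[(2R)-3,3-dimethyloxiran-2-yl]-2-methyl-2-(triethylsilyloxy)butanal, via secondary ozonide 4 (not isolated)
Conditions: O3, CH2Cl2, −78 °C; then PPh3, −78 °C to rt
Reagents that add atoms: ozone, [O-][O+]=O
Why: Ozonolysis with reductive work-up cleaves the only remaining alkene, the epoxide and silyl ether are inert to ozone, and the aldehyde cannot enolise or epimerise because its α-carbon is fully substituted.

Step 4
Reactants: 5 (2S)-4-[(2R)-3,3-dimethyloxiran-2-yl]-2-methyl-2-(triethylsilyloxy)butanal; 6 methyl (triphenylphosphoranylidene)acetate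
Product: 7 methyl (2E,4S)-6-[(2R)-3,3-dimethyloxiran-2-yl]-4-methyl-4-(triethylsilyloxy)hex-2-enoate
Conditions: toluene, 60 °C
Reagents that add atoms: none
Why: Wittig olefination with a stabilised ylide should give the E-enoate under neutral conditions that leave the epoxide and the silyl ether alone.

Step 5
Reactants: 7 methyl (2E,4S)-6-[(2R)-3,3-dimethyloxiran-2-yl]-4-methyl-4-(triethylsilyloxy)hex-2-enoate
Product: 9 methyl 2-[(1R,3R,6S)-3-hydroxy-2,2,6-trimethyl-6-(triethylsilyloxy)cyclohexyl]acetate, via bis-titanium alkoxide enolate 8 (not isolated)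
Conditions: Cp2TiCl2 (2.5 equiv), Mn dust (8 equiv), THF, rt, slow addition of 7 (0.01 M final); then aq. NaH2PO4
Reagents that add atoms: none
Why: Cp2TiCl, made in the flask from Cp2TiCl2 and manganese, gives one electron to the oxirane and breaks the C2–O bond on the more substituted side, so that a tertiary C2 radical and a C3 alkoxide on tetravalent titanium arise, driven by release of ring strain. The nucleophilic tertiary radical adds to the electron-poor β-carbon C1 of the enoate in a 6-exo-trig closure that forms the C1–C2 bond and the only carbocycle, and a second Cp2TiCl reduces the α-ester radical to a titanium enolate (8) that is protonated at C7 on work-up; the closest known reaction type is the titanocene chloride-mediated reductive epoxide opening with radical cyclisation onto acrylate acceptors. The one new stereocentre, C1, is controlled by C6 through a chair-like transition state in which the C6 methyl stays equatorial (axial, it would meet the axial C2 methyl in a syn-pentane contact), the silyloxy group is axial and the enoate arm is equatorial, hence cis to the C6 oxygen (1R). C3 keeps the configuration of the epoxide carbon, whose C–O bond is not touched, and its titanium alkoxide sits equatorial in the same chair, so the (2R)-oxirane is the matched case. The step needs regioselective opening to the tertiary radical, ring closure faster than capture of that radical by a second titanium centre (which would give the open-chain allylic alcohol or the reduced chain), and this facial choice; the radical-stabilising gem-dimethyl terminus, the steric shielding of a tertiary radical against Cp2TiCl together with the activated acceptor and high dilution, and the fully substituted C6 secure them. Because the radical transition state is early, it can join the quaternary C2 to a carbon that stands next to the fully substituted C6, where an enolate or carbocation alkylation would not.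

Step 6
Reactants: 9 methyl 2-[(1R,3R,6S)-3-hydroxy-2,2,6-trimethyl-6-(triethylsilyloxy)cyclohexyl]acetate
Product: 10 methyl 2-[(1R,6S)-2,2,6-trimethyl-3-oxo-6-(triethylsilyloxy)cyclohexyl]acetate
Conditions: Dess–Martin periodinane, NaHCO3, CH2Cl2, 0 °C to rt
Reagents that add atoms: none
Why: Dess–Martin oxidation should convert the hindered secondary carbinol to the C3 ketone under buffered conditions that spare the silyl ether and ester, and no stereocentre stands α to the new carbonyl.

Step 7
Reactants: 10 methyl 2-[(1R,6S)-2,2,6-trimethyl-3-oxo-6-(triethylsilyloxy)cyclohexyl]acetate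
Product: 11 methyl 2-[(1R,6S)-2,2,6-trimethyl-6-(triethylsilyloxy)-3-(trimethylsilyloxy)cyclohex-3-en-1-yl]acetate
Conditions: TMSOTf, Et3N, CH2Cl2, 0 °C
Reagents that add atoms: trimethylsilyl trifluoromethanesulfonate, C[Si](C)(C)OS(=O)(=O)C(F)(F)F
Why: Soft enolisation silylates the ketone much faster than the methyl ester, and since C2 is quaternary the enol ether can only form towards C4.

Step 8
Reactants: 11 methyl 2-[(1R,6S)-2,2,6-trimethyl-6-(triethylsilyloxy)-3-(trimethylsilyloxy)cyclohex-3-en-1-yl]acetate
Product: 12 methyl 2-[(1R,6S)-2,2,6-trimethyl-3-oxo-6-(triethylsilyloxy)cyclohex-4-en-1-yl]acetate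
Conditions: Pd(OAc)2 (1.1 equiv), MeCN, rt
Reagents that add atoms: none
Why: Saegusa–Ito oxidation, in which divalent palladium takes the enol ether to a palladium enolate at C4 and β-hydride elimination from C5 gives the C4=C5 enone, with the regiochemistry fixed by the enol ether.

Step 9
Reactants: 12 methyl 2-[(1R,6S)-2,2,6-trimethyl-3-oxo-6-(triethylsilyloxy)cyclohex-4-en-1-yl]acetate
Product: 14 2-[(1R,6S)-2,2,6-trimethyl-3-oxo-6-(triethylsilyloxy)cyclohex-4-en-1-yl]acetic acid, via lithium carboxylate 13 (not isolated)
Conditions: LiOH, THF/H2O, 0 °C to rt; then 1 M HCl to pH 4, 0 °C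
Reagents that add atoms: lithium hydroxide, [Li+].[OH-]
Why: Saponification of an unhindered methyl ester; hydroxide at this temperature is too weak a base to enolise the ester (so no retro-Michael opening of the C1–C2 bond), the enone has no α′- or γ-hydrogen, and the tertiary silyl ether should survive brief acidification to pH 4.

Step 10
Reactants: 14 2-[(1R,6S)-2,2,6-trimethyl-3-oxo-6-(triethylsilyloxy)cyclohex-4-en-1-yl]acetic acid
Product: 15 S-phenyl 2-[(1R,6S)-2,2,6-trimethyl-3-oxo-6-(triethylsilyloxy)cyclohex-4-en-1-yl]ethanethioate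
Conditions: PhSH (1.05 equiv), DCC, DMAP (5 mol%), CH2Cl2, −20 to 0 °C
Reagents that add atoms: benzenethiol, Sc1ccccc1
Why: Steglich thioesterification, in which acyl transfer to the thiol should outrun conjugate addition because the enone β-carbon C5 is neopentylic (next to quaternary C6) and only a slight excess of thiol is present.

Step 11
Reactants: 16 but-2-yn-1-ol
Product: 18 (2Z)-3-iodobut-2-en-1-ol, via cyclic alkenylalanate 17 (not isolated)
Conditions: NaAlH2(OCH2CH2OMe)2, THF, 0 °C to rt; then I2, −78 °C
Reagents that add atoms: iodine, II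
Why: Alkoxide-directed trans-hydroalumination delivers hydride to C2 and aluminium to C3 within a five-membered oxa-aluminacycle, and iodinolysis of the C–Al bond with retention places iodine cis to CH2OH (Z).

Step 12
Reactants: 18 (2Z)-3-iodobut-2-en-1-ol
Product: 19 (2Z)-3-(tributylstannyl)but-2-en-1-ol
Conditions: (Bu3Sn)2 (1.5 equiv), PdCl2(PPh3)2 (5 mol%), THF, 50 °C
Reagents that add atoms: hexabutylditin, CCCC[Sn](CCCC)(CCCC)[Sn](CCCC)(CCCC)CCCC
Why: Palladium-catalysed stannylation of an alkenyl iodide (oxidative addition to zerovalent palladium, Sn–Sn transmetallation, reductive elimination) proceeds with retention of alkene geometry and tolerates the free alcohol.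

Step 13
Reactants: 19 (2Z)-3-(tributylstannyl)but-2-en-1-ol; 20 decanoyl chloride
Product: 21 (2Z)-3-(tributylstannyl)but-2-en-1-yl decanoate
Conditions: pyridine, DMAP (cat.), CH2Cl2, 0 °C
Reagents that add atoms: none
Why: Acylation of the primary allylic alcohol with excess base avoids protodestannylation, and installing the decanoate before the coupling means no free (Z)-γ-hydroxy enone, which would cyclise and dehydrate to a furan, is ever formed.

Step 14
Reactants: 15 S-phenyl 2-[(1R,6S)-2,2,6-trimethyl-3-oxo-6-(triethylsilyloxy)cyclohex-4-en-1-yl]ethanethioate; 21 (2Z)-3-(tributylstannyl)but-2-en-1-yl decanoate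
Product: 22 (2Z)-3-methyl-4-oxo-5-[(1R,6S)-2,2,6-trimethyl-3-oxo-6-(triethylsilyloxy)cyclohex-4-en-1-yl]pent-2-en-1-yl decanoate
Conditions: Pd2(dba)3 (5 mol%), tri(2-furyl)phosphine (20 mol%), CuO2PPh2 (1.5 equiv), THF/hexane, rt
Reagents that add atoms: none
Why: Liebeskind–Srogl thioester–organostannane coupling, in which the monovalent copper phosphinate activates the C–S bond towards zerovalent palladium and takes up thiolate and tin, so the ketone forms under neutral, base-free conditions with retention of the Z geometry and without touching the ring enone, silyl ether or decanoate.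

Step 15
Reactants: 22 (2Z)-3-methyl-4-oxo-5-[(1R,6S)-2,2,6-trimethyl-3-oxo-6-(triethylsilyloxy)cyclohex-4-en-1-yl]pent-2-en-1-yl decanoate
Product: 23 (2Z)-5-[(1R,6S)-6-hydroxy-2,2,6-trimethyl-3-oxocyclohex-4-en-1-yl]-3-methyl-4-oxopent-2-en-1-yl decanoate (CNP0241324.1)
Conditions: HF·pyridine, pyridine, THF, 0 °C to rt
Reagents that add atoms: none
Why: Fluoride-mediated cleavage of the triethylsilyl ether under pyridine-buffered conditions, which contain no base or nucleophile strong enough to cleave the decanoate, isomerise the Z-enone or open the ring by retro-Michael reaction.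

**Compound list**

1 | (S)-linalool, (3S)-3,7-dimethylocta-1,6-dien-3-ol | C=C[C@@](C)(O)CCC=C(C)C | starting material
2 | triethyl{[(3S)-3,7-dimethylocta-1,6-dien-3-yl]oxy}silane | C=C[C@@](C)(O[Si](CC)(CC)CC)CCC=C(C)C | intermediate
3 | triethyl{[(3S)-5-[(2R)-3,3-dimethyloxiran-2-yl]-3-methylpent-1-en-3-yl]oxy}silane | C=C[C@@](C)(O[Si](CC)(CC)CC)CC[C@H]1OC1(C)C | intermediate
4 | 3-{(2S)-4-[(2R)-3,3-dimethyloxiran-2-yl]-2-(triethylsilyloxy)butan-2-yl}-1,2,4-trioxolane (secondary ozonide, both configurations at the trioxolane carbon) | C1(OCOO1)[C@@](C)(O[Si](CC)(CC)CC)CC[C@H]2OC2(C)C | intermediate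
5 | (2S)-4-[(2R)-3,3-dimethyloxiran-2-yl]-2-methyl-2-(triethylsilyloxy)butanal | O=C[C@@](C)(O[Si](CC)(CC)CC)CC[C@H]1OC1(C)C | intermediate
6 | methyl (triphenylphosphoranylidene)acetate | COC(=O)C=P(c1ccccc1)(c1ccccc1)c1ccccc1 | starting material
7 | methyl (2E,4S)-6-[(2R)-3,3-dimethyloxiran-2-yl]-4-methyl-4-(triethylsilyloxy)hex-2-enoate | COC(=O)/C=C/[C@@](C)(O[Si](CC)(CC)CC)CC[C@H]1OC1(C)C | intermediate
8 | C3 alkoxide and ester enolate of 9 on two Cp2TiCl units (tetravalent titanium; cyclopentadienyl rings drawn σ-bonded) | COC(O[Ti](Cl)(C1C=CC=C1)C1C=CC=C1)=C[C@@H]1C(C)(C)[C@H](O[Ti](Cl)(C2C=CC=C2)C2C=CC=C2)CC[C@]1(C)O[Si](CC)(CC)CC | intermediate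
9 | methyl 2-[(1R,3R,6S)-3-hydroxy-2,2,6-trimethyl-6-(triethylsilyloxy)cyclohexyl]acetate | COC(=O)C[C@@H]1C(C)(C)[C@H](O)CC[C@]1(C)O[Si](CC)(CC)CC | intermediate
10 | methyl 2-[(1R,6S)-2,2,6-trimethyl-3-oxo-6-(triethylsilyloxy)cyclohexyl]acetate | COC(=O)C[C@@H]1C(C)(C)C(=O)CC[C@]1(C)O[Si](CC)(CC)CC | intermediate
11 | methyl 2-[(1R,6S)-2,2,6-trimethyl-6-(triethylsilyloxy)-3-(trimethylsilyloxy)cyclohex-3-en-1-yl]acetate | COC(=O)C[C@@H]1C(C)(C)C(O[Si](C)(C)C)=CC[C@]1(C)O[Si](CC)(CC)CC | intermediate
12 | methyl 2-[(1R,6S)-2,2,6-trimethyl-3-oxo-6-(triethylsilyloxy)cyclohex-4-en-1-yl]acetate | COC(=O)C[C@@H]1C(C)(C)C(=O)C=C[C@]1(C)O[Si](CC)(CC)CC | intermediate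
13 | lithium 2-[(1R,6S)-2,2,6-trimethyl-3-oxo-6-(triethylsilyloxy)cyclohex-4-en-1-yl]acetate | [Li+].[O-]C(=O)C[C@@H]1C(C)(C)C(=O)C=C[C@]1(C)O[Si](CC)(CC)CC | intermediate
14 | 2-[(1R,6S)-2,2,6-trimethyl-3-oxo-6-(triethylsilyloxy)cyclohex-4-en-1-yl]acetic acid | OC(=O)C[C@@H]1C(C)(C)C(=O)C=C[C@]1(C)O[Si](CC)(CC)CC | intermediate
15 | S-phenyl 2-[(1R,6S)-2,2,6-trimethyl-3-oxo-6-(triethylsilyloxy)cyclohex-4-en-1-yl]ethanethioate | O=C(Sc1ccccc1)C[C@@H]1C(C)(C)C(=O)C=C[C@]1(C)O[Si](CC)(CC)CC | intermediate
16 | but-2-yn-1-ol | CC#CCO | starting material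
17 | sodium 2,2-bis(2-methoxyethoxy)-3-methyl-2,5-dihydro-1,2-oxaaluminol-2-uide (cyclic alkenylalanate) | CC1=CCO[Al-]1(OCCOC)OCCOC.[Na+] | intermediate
18 | (2Z)-3-iodobut-2-en-1-ol | C/C(I)=C/CO | intermediate
19 | (2Z)-3-(tributylstannyl)but-2-en-1-ol | C/C(=C/CO)[Sn](CCCC)(CCCC)CCCC | intermediate
20 | decanoyl chloride | CCCCCCCCCC(=O)Cl | starting material
21 | (2Z)-3-(tributylstannyl)but-2-en-1-yl decanoate | CCCCCCCCCC(=O)OC/C=C(/C)[Sn](CCCC)(CCCC)CCCC | intermediate
22 | (2Z)-3-methyl-4-oxo-5-[(1R,6S)-2,2,6-trimethyl-3-oxo-6-(triethylsilyloxy)cyclohex-4-en-1-yl]pent-2-en-1-yl decanoate | CCCCCCCCCC(=O)OC/C=C(/C)C(=O)C[C@@H]1C(C)(C)C(=O)C=C[C@]1(C)O[Si](CC)(CC)CC | intermediate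
23 | (2Z)-5-[(1R,6S)-6-hydroxy-2,2,6-trimethyl-3-oxocyclohex-4-en-1-yl]-3-methyl-4-oxopent-2-en-1-yl decanoate | CCCCCCCCCC(=O)OC/C=C(/C)C(=O)C[C@@H]1C(C)(C)C(=O)C=C[C@]1(C)O | target

**Step count**

Total: 15 steps. Longest linear sequence: 12 steps (steps 1–10, 14, 15); the stannane arm is 3 steps (11–13).

**Steps most likely to fail**

1. Step 5. The tertiary radical may be reduced, or lose a β-hydrogen after capture by titanium, before it closes the ring, and the chair preference (axial silyloxy against axial methyl at C6) may give only moderate facial selectivity at C1. The fallback makes the same C2 radical without titanium. It sets out from 7: Et2Al(TMP), prepared from Et2AlCl and lithium 2,2,6,6-tetramethylpiperidide (toluene, 0 °C), would isomerise the oxirane by syn-elimination of a methyl hydrogen, without cationic character that could let the silyl ether oxygen attack, to the isopropenyl carbinol methyl (2E,4S,7R)-7-hydroxy-4,8-dimethyl-4-(triethylsilyloxy)nona-2,8-dienoate F1. Fe(acac)3 and PhSiH3 in EtOH/ethylene glycol at 60 °C (hydrogen-atom-transfer reductive olefin coupling, intramolecular) would then put a hydrogen on the terminal CH2, form the tertiary C2 radical and close the C1–C2 bond onto the enoate through the same chair. The fallback comes back to the route at 9.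

2. Step 14. The α-methyl-substituted alkenyl group may transfer slowly from tin, zerovalent palladium may ionise the allylic decanoate, and the Z-enone (carbonyl cis to C11, the less stable geometry) may isomerise by reversible conjugate addition of phosphine or thiolate. The fallback forms the C8–C9 bond by carbonyl addition and sets out from 12. iBu2AlH (CH2Cl2, −78 to 0 °C) would reduce ester and enone to (4S,5R)-5-(2-hydroxyethyl)-4,6,6-trimethyl-4-(triethylsilyloxy)cyclohex-2-en-1-ol F2. Dess–Martin periodinane would oxidise both carbinols to 2-[(1R,6S)-2,2,6-trimethyl-3-oxo-6-(triethylsilyloxy)cyclohex-4-en-1-yl]acetaldehyde F3. In parallel, 18 would be acylated with 20 (pyridine, DMAP, CH2Cl2) to (2Z)-3-iodobut-2-en-1-yl decanoate F4. A Nozaki–Hiyama–Kishi reaction (CrCl2, NiCl2 cat., DMSO, rt) would add the alkenyl chromium from F4 to the aldehyde of F3, not to the hindered ring enone, with retention of geometry, giving (2Z)-4-hydroxy-3-methyl-5-[(1R,6S)-2,2,6-trimethyl-3-oxo-6-(triethylsilyloxy)cyclohex-4-en-1-yl]pent-2-en-1-yl decanoate F5 as a mixture of carbinol epimers. Dess–Martin oxidation (NaHCO3) of F5 comes back to the route at 22.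

3. Step 10. Thiolate may add to the ring enone in competition with acyl transfer, and the free acid may lose its silyl group and lactonise onto C6–O while it waits. The fallback avoids thiol altogether and sets out from 14. 1-Chloro-N,N,2-trimethylprop-1-en-1-amine (CH2Cl2, 0 °C) would give, under neutral conditions, 2-[(1R,6S)-2,2,6-trimethyl-3-oxo-6-(triethylsilyloxy)cyclohex-4-en-1-yl]acetyl chloride F6. A Stille acylation of F6 with 21 (PdCl2(PPh3)2 cat., toluene, 50 °C) would by-pass 15 and come back to the route at 22.

**Further compounds**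

F1 | step 5 | methyl (2E,4S,7R)-7-hydroxy-4,8-dimethyl-4-(triethylsilyloxy)nona-2,8-dienoate | COC(=O)/C=C/[C@@](C)(O[Si](CC)(CC)CC)CC[C@@H](O)C(C)=C
F2 | step 14 | (4S,5R)-5-(2-hydroxyethyl)-4,6,6-trimethyl-4-(triethylsilyloxy)cyclohex-2-en-1-ol (both C1 epimers) | OCC[C@@H]1C(C)(C)C(O)C=C[C@]1(C)O[Si](CC)(CC)CC
F3 | step 14 | 2-[(1R,6S)-2,2,6-trimethyl-3-oxo-6-(triethylsilyloxy)cyclohex-4-en-1-yl]acetaldehyde | O=CC[C@@H]1C(C)(C)C(=O)C=C[C@]1(C)O[Si](CC)(CC)CC
F4 | step 14 | (2Z)-3-iodobut-2-en-1-yl decanoate | CCCCCCCCCC(=O)OC/C=C(/C)I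
F5 | step 14 | (2Z)-4-hydroxy-3-methyl-5-[(1R,6S)-2,2,6-trimethyl-3-oxo-6-(triethylsilyloxy)cyclohex-4-en-1-yl]pent-2-en-1-yl decanoate (both C4 epimers) | CCCCCCCCCC(=O)OC/C=C(/C)C(O)C[C@@H]1C(C)(C)C(=O)C=C[C@]1(C)O[Si](CC)(CC)CC
F6 | step 10 | 2-[(1R,6S)-2,2,6-trimethyl-3-oxo-6-(triethylsilyloxy)cyclohex-4-en-1-yl]acetyl chloride | O=C(Cl)C[C@@H]1C(C)(C)C(=O)C=C[C@]1(C)O[Si](CC)(CC)CC
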